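**Retrosynthetic overview**
- Target 18 comes from its di-O-benzyl ether 17 by hydrogenolysis of the two benzyl ethers as the last step.
- 17 is disconnected across the pyrone at C4–C5 and O1–C2 into arylmethylmalonyl dichloride 13 and silyl enol ether 15; the pyrone is the only ring made in the route and is closed last.
- The strategy rests on this feature: pyrone O1, C6 (ethyl) and C5 (methyl) are the enol of symmetrical pentan-3-one, and C2, C3, C4 plus the bridging CH2 are a benzyl-type substituted malonyl unit, so only one regiochemical outcome is possible.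
- 13 comes from aldehyde 8 and Meldrum's acid 9 by reductive Knoevenagel alkylation, hydrolysis and chlorination.
- 8 comes from phloroglucinol 3 and (R)-2-methylbutanoic acid 1 by Friedel–Crafts acylation, para-O-methylation, Vilsmeier formylation and bis-benzylation; the benzene ring and the stereocentre are bought.

Key step: step 10

Remark on the chemistry: the (R) centre is taken from enantiopure acid 1 and must be carried unchanged through the route. Silyl enol ether 15 is drawn as the Z isomer; its geometry is lost in the pyrone, so an isomer mixture can be used.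

**Step 1**
Reactants: 1 (2R)-2-methylbutanoic acid
Product: 2 (2R)-2-methylbutanoyl chloride
Conditions: (COCl)2 (1.2 equiv), DMF (cat.), CH2Cl2, 0 °C → rt; used after careful concentration
Reagents that add atoms: oxalyl chloride, ClC(=O)C(=O)Cl
Why: Acid chloride formation with oxalyl chloride and catalytic DMF runs at or below room temperature without enolising the α-carbon, so the (R) configuration should be kept.

**Step 2**
Reactants: 2 (2R)-2-methylbutanoyl chloride; 3 phloroglucinol (benzene-1,3,5-triol)
Product: 4 (2R)-2-methyl-1-(2,4,6-trihydroxyphenyl)butan-1-one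
Conditions: AlCl3 (3.5 equiv), PhNO2/CH2Cl2, 0 °C → rt; cold aq. HCl work-up
Reagents that add atoms: none
Why: Friedel–Crafts C-acylation of the very nucleophilic phloroglucinol ring should stop at the mono-ketone because the aluminium-chelated product is deactivated, and at low temperature the acylium ion should be captured faster than it enolises, so the (R) centre is carried through.

**Step 3**
Reactants: 4 (2R)-2-methyl-1-(2,4,6-trihydroxyphenyl)butan-1-one
Product: 5 (2R)-1-(2,6-dihydroxy-4-methoxyphenyl)-2-methylbutan-1-one
Conditions: Me2SO4 (1.0 equiv), K2CO3 (1.0 equiv), acetone, rt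
Reagents that add atoms: dimethyl sulfate, COS(=O)(=O)OC
Why: Williamson methylation; the 4-OH is para to the ketone, the most acidic and the only phenol not hydrogen-bonded to the carbonyl, so one equivalent of base and alkylating agent should methylate it selectively.

**Step 4**
Reactants: 5 (2R)-1-(2,6-dihydroxy-4-methoxyphenyl)-2-methylbutan-1-one
Product: 7 2,4-dihydroxy-6-methoxy-3-[(2R)-2-methylbutanoyl]benzaldehyde, via aryl dimethyliminium chloride 6 (not isolated)
Conditions: POCl3 (1.2 equiv), DMF (3 equiv), EtOAc, 0 °C → rt; then H2O, rt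
Reagents that add atoms: N,N-dimethylformamide, CN(C)C=O; water, O; phosphoryl chloride, O=P(Cl)(Cl)Cl (chloride counter-ion of 6 only)
Why: Vilsmeier–Haack formylation of an electron-rich phenol; the two free ring positions of 5 are equivalent by symmetry, and the first formyl group deactivates the ring toward a second substitution.

**Step 5**
Reactants: 7 2,4-dihydroxy-6-methoxy-3-[(2R)-2-methylbutanoyl]benzaldehyde
Product: 8 2,4-bis(benzyloxy)-6-methoxy-3-[(2R)-2-methylbutanoyl]benzaldehyde
Conditions: BnBr (2.5 equiv), K2CO3 (2.5 equiv), DMF, rt → 50 °C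
Reagents that add atoms: benzyl bromide, BrCc1ccccc1
Why: Williamson O-benzylation of both chelated phenols in a dipolar aprotic solvent; the two carbonyl groups make C-benzylation of the ring unlikely, and carbonate is too weak a base to enolise the ketone.

**Step 6**
Reactants: 8 2,4-bis(benzyloxy)-6-methoxy-3-[(2R)-2-methylbutanoyl]benzaldehyde; 9 Meldrum's acid (2,2-dimethyl-1,3-dioxane-4,6-dione)
Product: 11 5-({2,4-bis(benzyloxy)-6-methoxy-3-[(2R)-2-methylbutanoyl]phenyl}methyl)-2,2-dimethyl-1,3-dioxane-4,6-dione, via arylidene Meldrum's acid 10 (not isolated)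
Conditions: Hantzsch ester (diethyl 2,6-dimethyl-1,4-dihydropyridine-3,5-dicarboxylate, 1.1 equiv), L-proline (20 mol %), EtOH, rt
Reagents that add atoms: none
Why: Proline-catalysed Knoevenagel condensation with the strongly C–H acidic Meldrum's acid is followed in the same flask by conjugate hydride transfer from the Hantzsch ester to the electron-poor arylidene (three-component reductive alkylation), which leaves the hindered aryl ketone untouched.

**Step 7**
Reactants: 11 5-({2,4-bis(benzyloxy)-6-methoxy-3-[(2R)-2-methylbutanoyl]phenyl}methyl)-2,2-dimethyl-1,3-dioxane-4,6-dione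
Product: 12 2-({2,4-bis(benzyloxy)-6-methoxy-3-[(2R)-2-methylbutanoyl]phenyl}methyl)propanedioic acid
Conditions: 2 M aq. HCl/THF (1:1), 40 °C; extraction and drying below 40 °C
Reagents that add atoms: water, O
Why: Acid-catalysed hydrolysis of the cyclic isopropylidene acylal releases acetone and the malonic acid well below the temperature at which it decarboxylates; benzyl ethers and the hindered ketone should tolerate dilute acid.

**Step 8**
Reactants: 12 2-({2,4-bis(benzyloxy)-6-methoxy-3-[(2R)-2-methylbutanoyl]phenyl}methyl)propanedioic acid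
Product: 13 2-({2,4-bis(benzyloxy)-6-methoxy-3-[(2R)-2-methylbutanoyl]phenyl}methyl)propanedioyl dichloride
Conditions: (COCl)2 (3 equiv), DMF (cat.), CH2Cl2, 0 °C → rt; concentrate, strip with toluene, use crude at once
Reagents that add atoms: oxalyl chloride, ClC(=O)C(=O)Cl
Why: Oxalyl chloride with catalytic DMF converts both carboxylic acids to acyl chlorides under mild, base-free conditions, and because both positions ortho to the side chain are substituted an intramolecular Friedel–Crafts acylation is not possible.

**Step 9**
Reactants: 14 pentan-3-one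
Product: 15 (Z)-3-(trimethylsilyloxy)pent-2-ene
Conditions: TMSOTf (1.05 equiv), Et3N (1.2 equiv), Et2O, 0 °C → rt; decant from the ammonium salt, distil
Reagents that add atoms: trimethylsilyl trifluoromethanesulfonate, C[Si](C)(C)OS(=O)(=O)C(F)(F)F
Why: Soft enolisation and O-silylation of a ketone with a silyl triflate and a tertiary amine; pentan-3-one is symmetrical, so only one regioisomeric enol ether can form.

**Step 10**
Reactants: 13 2-({2,4-bis(benzyloxy)-6-methoxy-3-[(2R)-2-methylbutanoyl]phenyl}methyl)propanedioyl dichloride; 15 (Z)-3-(trimethylsilyloxy)pent-2-ene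
Product: 17 3-({2,4-bis(benzyloxy)-6-methoxy-3-[(2R)-2-methylbutanoyl]phenyl}methyl)-6-ethyl-4-hydroxy-5-methyl-2H-pyran-2-one, via diketo acid chloride 16 (not isolated)
Conditions: 15 (1.1 equiv) added slowly to 13, Et2O, −78 °C → rt, 16 h; aqueous work-up
Reagents that add atoms: none
Why: Effenberger-type pyrone synthesis: the nucleophilic C2 of silyl enol ether 15 attacks one acyl chloride of 13 (or the chlorocarbonylketene that 13 forms by loss of HCl), chlorotrimethylsilane is expelled and the C4–C5 bond is made, giving diketo acid chloride 16. The enol oxygen of the former pentanone carbonyl then adds to the remaining acyl chloride and chloride leaves (6-exo-trig addition–elimination, forming O1–C2), and tautomerisation of the pyran-2,4-dione gives the aromatic 4-hydroxy-2-pyrone. The closest known reactions are the condensations of malonyl dichlorides or chlorocarbonylketenes with ketone silyl enol ethers to give 4-hydroxy-2-pyrones. No stereocentre is created, since the two sp3 carbons of 16 become sp2 in the pyrone, and the existing (R) centre should not be touched because the medium is base-free and cold and its ketone is shielded by two ortho benzyloxy groups. The step needs acylation at carbon before oxygen, which is the normal course for silyl enol ethers with acyl chlorides in the absence of fluoride or amine, and a single regiochemistry, which the symmetry of pentan-3-one guarantees. Both ring positions ortho to the side chain of 13 are substituted, so Friedel–Crafts closure to an indanone cannot compete.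

**Step 11**
Reactants: 17 3-({2,4-bis(benzyloxy)-6-methoxy-3-[(2R)-2-methylbutanoyl]phenyl}methyl)-6-ethyl-4-hydroxy-5-methyl-2H-pyran-2-one
Product: 18 3-({2,4-dihydroxy-6-methoxy-3-[(2R)-2-methylbutanoyl]phenyl}methyl)-6-ethyl-4-hydroxy-5-methyl-2H-pyran-2-one (CNP0199908.1)
Conditions: H2 (1 atm), 10% Pd/C, EtOAc, rt; stopped as soon as 17 is consumed
Reagents that add atoms: none
Why: Palladium-catalysed hydrogenolysis of aryl benzyl ethers under neutral conditions; the tetrasubstituted C5–C6 bond of the pyrone and the chelated, hindered aryl ketone are expected to resist reduction at one atmosphere.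

**Compound list**
1 | (2R)-2-methylbutanoic acid | OC(=O)[C@H](C)CC | starting material
2 | (2R)-2-methylbutanoyl chloride | ClC(=O)[C@H](C)CC | intermediate
3 | phloroglucinol (benzene-1,3,5-triol) | Oc1cc(O)cc(O)c1 | starting material
4 | (2R)-2-methyl-1-(2,4,6-trihydroxyphenyl)butan-1-one | O=C([C@H](C)CC)c1c(O)cc(O)cc1O | intermediate
5 | (2R)-1-(2,6-dihydroxy-4-methoxyphenyl)-2-methylbutan-1-one | COc1cc(O)c(C(=O)[C@H](C)CC)c(O)c1 | intermediate
6 | N-({2,4-dihydroxy-6-methoxy-3-[(2R)-2-methylbutanoyl]phenyl}methylidene)-N-methylmethanaminium chloride | C[N+](C)=Cc1c(OC)cc(O)c(C(=O)[C@H](C)CC)c1O.[Cl-] | intermediate (not isolated)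
7 | 2,4-dihydroxy-6-methoxy-3-[(2R)-2-methylbutanoyl]benzaldehyde | O=Cc1c(OC)cc(O)c(C(=O)[C@H](C)CC)c1O | intermediate
8 | 2,4-bis(benzyloxy)-6-methoxy-3-[(2R)-2-methylbutanoyl]benzaldehyde | O=Cc1c(OC)cc(OCc2ccccc2)c(C(=O)[C@H](C)CC)c1OCc1ccccc1 | intermediate
9 | Meldrum's acid (2,2-dimethyl-1,3-dioxane-4,6-dione) | CC1(C)OC(=O)CC(=O)O1 | starting material
10 | 5-({2,4-bis(benzyloxy)-6-methoxy-3-[(2R)-2-methylbutanoyl]phenyl}methylidene)-2,2-dimethyl-1,3-dioxane-4,6-dione | CC1(C)OC(=O)C(=Cc2c(OC)cc(OCc3ccccc3)c(C(=O)[C@H](C)CC)c2OCc2ccccc2)C(=O)O1 | intermediate (not isolated)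
11 | 5-({2,4-bis(benzyloxy)-6-methoxy-3-[(2R)-2-methylbutanoyl]phenyl}methyl)-2,2-dimethyl-1,3-dioxane-4,6-dione | CC1(C)OC(=O)C(Cc2c(OC)cc(OCc3ccccc3)c(C(=O)[C@H](C)CC)c2OCc2ccccc2)C(=O)O1 | intermediate
12 | 2-({2,4-bis(benzyloxy)-6-methoxy-3-[(2R)-2-methylbutanoyl]phenyl}methyl)propanedioic acid | OC(=O)C(Cc1c(OC)cc(OCc2ccccc2)c(C(=O)[C@H](C)CC)c1OCc1ccccc1)C(=O)O | intermediate
13 | 2-({2,4-bis(benzyloxy)-6-methoxy-3-[(2R)-2-methylbutanoyl]phenyl}methyl)propanedioyl dichloride | O=C(Cl)C(Cc1c(OC)cc(OCc2ccccc2)c(C(=O)[C@H](C)CC)c1OCc1ccccc1)C(=O)Cl | intermediate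
14 | pentan-3-one | CCC(=O)CC | starting material
15 | (Z)-3-(trimethylsilyloxy)pent-2-ene | C/C=C(/CC)O[Si](C)(C)C | intermediate
16 | 2-({2,4-bis(benzyloxy)-6-methoxy-3-[(2R)-2-methylbutanoyl]phenyl}methyl)-4-methyl-3,5-dioxoheptanoyl chloride (mixture of isomers at the two transient sp3 carbons) | CCC(=O)C(C)C(=O)C(Cc1c(OC)cc(OCc2ccccc2)c(C(=O)[C@H](C)CC)c1OCc1ccccc1)C(=O)Cl | intermediate (not isolated)
17 | 3-({2,4-bis(benzyloxy)-6-methoxy-3-[(2R)-2-methylbutanoyl]phenyl}methyl)-6-ethyl-4-hydroxy-5-methyl-2H-pyran-2-one | CCc1oc(=O)c(Cc2c(OC)cc(OCc3ccccc3)c(C(=O)[C@H](C)CC)c2OCc2ccccc2)c(O)c1C | intermediate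
18 | 3-({2,4-dihydroxy-6-methoxy-3-[(2R)-2-methylbutanoyl]phenyl}methyl)-6-ethyl-4-hydroxy-5-methyl-2H-pyran-2-one | CCc1oc(=O)c(Cc2c(OC)cc(O)c(C(=O)[C@H](C)CC)c2O)c(O)c1C | target

**Step count**
Total: 11 steps. Longest linear sequence: 10 steps (steps 1–8, 10 and 11); step 9 is a one-step branch.

**Steps most likely to fail**

1. Step 10 (pyrone annulation). The enol ether may be acylated at oxygen instead of carbon. The dichloride may oligomerise through its ketene. An acyl chloride may lactonise onto the neighbouring benzyloxy oxygen with loss of the benzyl group, which can already begin during step 8. The hydrogen chloride set free may erode the α-stereocentre.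
Fallback: it sets out from silyl enol ether 15 and aldehyde 8 and returns at 17, bypassing 11, 12 and 13. Unsubstituted malonyl dichloride (ClC(=O)CC(=O)Cl) is condensed with 15 (Et2O, −78 °C → rt) to give 6-ethyl-4-hydroxy-5-methyl-2H-pyran-2-one F1. F1 is then joined to 8 by three-component reductive alkylation (L-proline cat., Hantzsch ester, CH2Cl2 or EtOH, rt). Knoevenagel condensation gives 3-arylidene-6-ethyl-5-methylpyran-2,4-dione F2, which should be reduced by the Hantzsch ester in the flask before it can add a second pyrone, giving 17.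

2. Step 2 (Friedel–Crafts acylation). The α-stereocentre may be partly lost by enolisation of the acyl chloride–AlCl3 complex or of the chelated product ketone.
Fallback: it sets out from acid chloride 2 and phloroglucinol 3 and returns at 4. 2 is converted (MeNH(OMe)·HCl, Et3N, CH2Cl2, 0 °C) into the Weinreb amide (2R)-N-methoxy-N,2-dimethylbutanamide F3. 3 is converted (MOMCl, iPr2NEt, CH2Cl2) into 1,3,5-tris(methoxymethoxy)benzene F4. Ortho-lithiation of F4 (n-BuLi, THF, 0 °C) gives 2,4,6-tris(methoxymethoxy)phenyllithium F5, which adds to F3 at −78 °C. The chelated tetrahedral adduct collapses only on aq. NH4Cl work-up, so the product ketone never meets base, and this gives (2R)-2-methyl-1-[2,4,6-tris(methoxymethoxy)phenyl]butan-1-one F6. HCl in MeOH at rt removes the three methoxymethyl groups and returns 4.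

3. Step 11 (hydrogenolysis). Over-reduction may saturate the pyrone C5–C6 bond or reduce the benzylic ketone before both benzyl ethers are cleaved.
Fallback: it sets out from 17 and returns at 18. The benzyl ethers are cleaved without hydrogen by Lewis-acid dealkylation with a cation scavenger (BCl3, pentamethylbenzene, CH2Cl2, −78 °C; aqueous work-up). Both benzyl ethers are ortho to the ketone and should be cleaved fast through chelation, while the unchelated methyl ether and the pyrone are left alone. This fallback makes no new compound (F0).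

**Further compounds**
F1 | step 10 | 6-ethyl-4-hydroxy-5-methyl-2H-pyran-2-one | CCc1oc(=O)cc(O)c1C
F2 | step 10 | 3-({2,4-bis(benzyloxy)-6-methoxy-3-[(2R)-2-methylbutanoyl]phenyl}methylidene)-6-ethyl-5-methyl-2H-pyran-2,4(3H)-dione | CCC1=C(C)C(=O)C(=Cc2c(OC)cc(OCc3ccccc3)c(C(=O)[C@H](C)CC)c2OCc2ccccc2)C(=O)O1
F3 | step 2 | (2R)-N-methoxy-N,2-dimethylbutanamide | CON(C)C(=O)[C@H](C)CC
F4 | step 2 | 1,3,5-tris(methoxymethoxy)benzene | COCOc1cc(OCOC)cc(OCOC)c1
F5 | step 2 | 2,4,6-tris(methoxymethoxy)phenyllithium | [Li]c1c(OCOC)cc(OCOC)cc1OCOC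
F6 | step 2 | (2R)-2-methyl-1-[2,4,6-tris(methoxymethoxy)phenyl]butan-1-one | COCOc1cc(OCOC)c(C(=O)[C@H](C)CC)c(OCOC)c1
F0 | step 11 | none | none
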